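## Retrosynthetic overview

- **Feature.** Labels run from C1 (alkyne CH) to C15 (ethyl CH3). In the oxocene O–C7–C8–C9=C10–C11–C12–C13, the ether carbon C7 is homoallylic to the ring alkene (C7–C8–C9=C10). This is the retron of an oxocarbenium–ene (Prins) closure, with C7 as the cation and C8=C9 as a terminal alkene that shifts to C9=C10.
- **Side chain, removed first.** C6 acetate; C2–C3 (Sonogashira); E-C3=C4 (hydrozirconation–iodination); C5–C6 (chelate-controlled propargylation of the C6 aldehyde); C12–Br from the (12R)-alcohol by inversion.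
- **Ring.** The oxocene is the only ring. It is closed once, at C7–C8, from an α-acetoxy ether, and C13 directs the new C7 centre (cis-2,8).
- **Ether.** The C13–O–C7 link is made by acylating the C13 alcohol with O-silylglycolic acid, followed by reductive acetylation.
- **C8–C15 alcohol.** It comes from (R)-trityl glycidyl ether (C11–C13, brings C12), allyl Grignard (C8–C10) and ethyl Grignard (C14–C15, chelate control sets C13).

Key step: step 9

Remark: the acetal carbon made in step 8 is carried as a mixture of epimers, because ionisation in step 9 planarises it.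

## Route

Step 1
Reactants: 1 (R)-trityl glycidyl ether; 2 allylmagnesium bromide
Product: 3 (2R)-1-(trityloxy)hex-5-en-2-ol
Conditions: 2 (1.5 equiv), CuI (10 mol %), THF, −30 → 0 °C
Reagents that add atoms: none
Why: Copper-catalysed Grignard opening of a terminal epoxide: SN2 attack at the unsubstituted carbon (the future C11) leaves the C–O bond of the stereocentre untouched, so the (R) centre of 1 is carried over as C12.

Step 2
Reactants: 3 (2R)-1-(trityloxy)hex-5-en-2-ol
Product: 4 (2R)-2-(benzyloxy)-1-(trityloxy)hex-5-ene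
Conditions: NaH, BnBr, n-Bu4NI (cat.), THF–DMF, 0 °C → rt
Reagents that add atoms: benzyl bromide, BrCc1ccccc1
Why: Williamson ether synthesis on the sodium alkoxide; benzyl is chosen because its oxygen can chelate magnesium in step 5 and the group withstands the hydride of step 8 and the Lewis acid of step 9.

Step 3
Reactants: 4 (2R)-2-(benzyloxy)-1-(trityloxy)hex-5-ene
Product: 5 (2R)-2-(benzyloxy)hex-5-en-1-ol
Conditions: p-TsOH·H2O (cat.), MeOH–CH2Cl2, rt
Reagents that add atoms: none
Why: Acid-catalysed SN1 solvolysis of the trityl ether, in which methanol traps the trityl cation while the benzyl ether and the alkene stay inert.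

Step 4
Reactants: 5 (2R)-2-(benzyloxy)hex-5-en-1-ol
Product: 6 (2R)-2-(benzyloxy)hex-5-enal
Conditions: Dess–Martin periodinane, CH2Cl2, 0 °C → rt
Reagents that add atoms: none
Why: Dess–Martin oxidation stops at the aldehyde and runs without base, so the enolisable α-benzyloxy centre C12 should keep its configuration if 6 is used at once.

Step 5
Reactants: 6 (2R)-2-(benzyloxy)hex-5-enal; 7 ethylmagnesium bromide
Product: 8 (3R,4R)-4-(benzyloxy)oct-7-en-3-ol
Conditions: MgBr2·OEt2, CH2Cl2, −78 °C; then 7 (Et2O solution), −78 °C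
Reagents that add atoms: none
Why: Cram-chelate-controlled Grignard addition: magnesium holds the carbonyl and benzyloxy oxygens syn-periplanar and the ethyl group attacks from the face that carries C12–H, which sets C13 as (R) in the syn (3R,4R) diol monoether.

Step 6
Reactants: 9 glycolic acid
Product: 11 2-(tert-butyldiphenylsilyloxy)acetic acid, via bis-silylated glycolate 10 (not isolated)
Conditions: TBDPSCl (2.2 equiv), imidazole, DMF, rt; then K2CO3, MeOH–THF–H2O, rt; acidify to pH 4
Reagents that add atoms: tert-butyldiphenylsilyl chloride, CC(C)(C)[Si](Cl)(c1ccccc1)c1ccccc1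
Why: Silylation of the hydroxyl and carboxyl groups, followed by selective mild-base hydrolysis of the much more labile silyl ester of 10, leaves the silyl ether acid.

Step 7
Reactants: 8 (3R,4R)-4-(benzyloxy)oct-7-en-3-ol; 11 2-(tert-butyldiphenylsilyloxy)acetic acid
Product: 12 (3R,4R)-4-(benzyloxy)oct-7-en-3-yl 2-(tert-butyldiphenylsilyloxy)acetate
Conditions: DCC, DMAP (cat.), CH2Cl2, 0 °C → rt
Reagents that add atoms: none
Why: Steglich esterification joins the C13 oxygen to C7 by acylation with retention at C13, which avoids an etherification between two hindered carbons.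

Step 8
Reactants: 12 (3R,4R)-4-(benzyloxy)oct-7-en-3-yl 2-(tert-butyldiphenylsilyloxy)acetate
Product: 14 1-acetoxy-2-(tert-butyldiphenylsilyloxy)ethyl ether of (3R,4R)-4-(benzyloxy)oct-7-en-3-ol (epimer mixture at the acetal carbon), via diisobutylaluminium hemiacetal 13 (not isolated)
Conditions: i-Bu2AlH, CH2Cl2, −78 °C; then pyridine, DMAP, Ac2O, −78 → −20 °C
Reagents that add atoms: acetic anhydride, CC(=O)OC(C)=O
Why: Reductive acetylation of an ester: i-Bu2AlH adds once at −78 °C, the tetrahedral aluminium hemiacetal 13 (stabilised by the neighbouring silyloxy oxygen) does not collapse, and it is acetylated in the flask to the α-acetoxy ether, whose new acetal centre needs no control.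

Step 9
Reactants: 14 1-acetoxy-2-(tert-butyldiphenylsilyloxy)ethyl ether of (3R,4R)-4-(benzyloxy)oct-7-en-3-ol
Product: 16 (2R,3R,8R,5Z)-3-(benzyloxy)-8-[(tert-butyldiphenylsilyloxy)methyl]-2-ethyl-3,4,7,8-tetrahydro-2H-oxocine, via (E)-oxocarbenium ion 15 (not isolated)
Conditions: SnBr4 (2.5 equiv), 2,6-di-tert-butyl-4-methylpyridine, CH2Cl2 (0.01 M), −78 → −20 °C
Reagents that add atoms: none
Why: SnBr4 pulls the acetate off either acetal epimer of 14 to give the (E)-oxocarbenium ion 15, whose C7 is attacked by the terminal alkene carbon C8 while a C10 hydrogen passes to the ether oxygen through a six-centre ene-like array and is then given up to the base, so C7–C8 forms and the alkene moves to C9=C10. The closest known reaction type is the Lewis-acid-promoted acetal–alkene (Prins or oxocarbenium–ene) cyclization of 5-hexenyl mixed acetals to cis-2,8-disubstituted oxocenes, here fed from an α-acetoxy ether as the cation source. The oxocene closes in the 8-endo-trig mode with respect to the alkene, because the 7-exo alternative through C9 would place a primary cation on C8. The new C7 centre is controlled by C13: in the chair-like transition state C13–H lies near the plane of the C=O+ unit and the ethyl and silyloxymethyl groups both sit pseudo-equatorial, which exposes one face of 15 and should give the cis (7R,13R) ether. The step needs loss of a C10 rather than a C8 hydrogen and a Z alkene; only C10–H can reach the ring oxygen in the ene array, and an E alkene would be badly strained in the eight-membered ring. High dilution, low temperature, excess SnBr4 (which also ties up the lone pairs of the C12 benzyloxy oxygen) and the hindered pyridine are meant to hold back acetal exchange between molecules, capture of 15 by the benzyl ether oxygen and acid-induced alkene migration.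

Step 10
Reactants: 16 (2R,3R,8R,5Z)-3-(benzyloxy)-8-[(tert-butyldiphenylsilyloxy)methyl]-2-ethyl-3,4,7,8-tetrahydro-2H-oxocine
Product: 17 (2R,3R,8R,5Z)-8-[(tert-butyldiphenylsilyloxy)methyl]-2-ethyl-3,4,7,8-tetrahydro-2H-oxocin-3-ol
Conditions: BCl3·SMe2, CH2Cl2, 0 °C → rt
Reagents that add atoms: none
Why: Lewis-acid-mediated benzyl ether cleavage: chloride attacks the benzylic carbon of the boron-complexed ether, the C12–O bond is not touched (retention), and the step is placed here because the only other functions, a silyl ether and an isolated alkene, are known to tolerate this reagent.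

Step 11
Reactants: 17 (2R,3R,8R,5Z)-8-[(tert-butyldiphenylsilyloxy)methyl]-2-ethyl-3,4,7,8-tetrahydro-2H-oxocin-3-ol
Product: 19 (2R,3S,8R,5Z)-3-bromo-8-[(tert-butyldiphenylsilyloxy)methyl]-2-ethyl-3,4,7,8-tetrahydro-2H-oxocine, via alkoxyphosphonium bromide 18 (not isolated)
Conditions: CBr4, P(n-C8H17)3, toluene, 70 °C
Reagents that add atoms: carbon tetrabromide, BrC(Br)(Br)Br
Why: Appel-type bromination: bromide displaces the phosphine oxide leaving group of 18 by SN2 from the rear and turns (12R)-OH into (12S)-Br, and a slim, strongly nucleophilic trialkylphosphine in a non-polar solvent is the combination that favours substitution over elimination at hindered carbinols next to a ring oxygen.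

Step 12
Reactants: 19 (2R,3S,8R,5Z)-3-bromo-8-[(tert-butyldiphenylsilyloxy)methyl]-2-ethyl-3,4,7,8-tetrahydro-2H-oxocine
Product: 20 [(2R,7S,8R,4Z)-7-bromo-8-ethyl-3,6,7,8-tetrahydro-2H-oxocin-2-yl]methanol
Conditions: HF·pyridine, pyridine–THF, 0 °C → rt
Reagents that add atoms: none
Why: Fluoride-driven cleavage of the Si–O bond under mildly acidic rather than basic conditions, so that E2 loss of HBr toward the allylic C11 hydrogens is avoided.

Step 13
Reactants: 20 [(2R,7S,8R,4Z)-7-bromo-8-ethyl-3,6,7,8-tetrahydro-2H-oxocin-2-yl]methanol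
Product: 21 (2R,7S,8R,4Z)-7-bromo-8-ethyl-3,6,7,8-tetrahydro-2H-oxocine-2-carbaldehyde
Conditions: Dess–Martin periodinane, CH2Cl2, 0 °C → rt
Reagents that add atoms: none
Why: Dess–Martin oxidation under neutral conditions gives the α-alkoxy aldehyde without epimerising C7 or disturbing the bromide and the alkene.

Step 14
Reactants: 21 (2R,7S,8R,4Z)-7-bromo-8-ethyl-3,6,7,8-tetrahydro-2H-oxocine-2-carbaldehyde; 22 allenyltributylstannane
Product: 23 (1R)-1-[(2R,7S,8R,4Z)-7-bromo-8-ethyl-3,6,7,8-tetrahydro-2H-oxocin-2-yl]but-3-yn-1-ol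
Conditions: MgBr2·OEt2 (3 equiv), CH2Cl2, −78 °C; then 22, −78 → −20 °C
Reagents that add atoms: none
Why: Chelation-controlled SE2′ propargylation: MgBr2 bridges the aldehyde oxygen and the ring oxygen (no second ether competes now that C12 bears bromine), the allenylstannane attacks through its γ-carbon from the face that carries C7–H, and this gives the homopropargylic alcohol with the syn (6R,7R) relationship.

Step 15
Reactants: 23 (1R)-1-[(2R,7S,8R,4Z)-7-bromo-8-ethyl-3,6,7,8-tetrahydro-2H-oxocin-2-yl]but-3-yn-1-ol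
Product: 25 (1R,3E)-1-[(2R,7S,8R,4Z)-7-bromo-8-ethyl-3,6,7,8-tetrahydro-2H-oxocin-2-yl]-4-iodobut-3-en-1-ol, via alkenylzirconocene chloride 24 (not isolated)
Conditions: Cp2ZrHCl (2.5 equiv), THF, 0 °C → rt; then I2, 0 °C
Reagents that add atoms: iodine, II
Why: Hydrozirconation–iodination: one equivalent of Cp2ZrHCl is consumed by the hydroxyl group, a second adds syn to the terminal alkyne with zirconium on the terminal carbon far faster than to the internal ring alkene, and iodinolysis of the C–Zr bond of 24 with retention fixes the E-C3=C4 geometry.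

Step 16
Reactants: 25 (1R,3E)-1-[(2R,7S,8R,4Z)-7-bromo-8-ethyl-3,6,7,8-tetrahydro-2H-oxocin-2-yl]-4-iodobut-3-en-1-ol; 26 trimethylsilylacetylene
Product: 27 (1R,3E)-1-[(2R,7S,8R,4Z)-7-bromo-8-ethyl-3,6,7,8-tetrahydro-2H-oxocin-2-yl]-6-(trimethylsilyl)hex-3-en-5-yn-1-ol
Conditions: 26, PdCl2(PPh3)2 (5 mol %), CuI (10 mol %), i-Pr2NH, THF, rt
Reagents that add atoms: none
Why: Sonogashira coupling proceeds with retention of the alkenyl iodide geometry, and the secondary alkyl bromide does not undergo oxidative addition to zerovalent palladium at room temperature.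

Step 17
Reactants: 27 (1R,3E)-1-[(2R,7S,8R,4Z)-7-bromo-8-ethyl-3,6,7,8-tetrahydro-2H-oxocin-2-yl]-6-(trimethylsilyl)hex-3-en-5-yn-1-ol
Product: 28 (1R,3E)-1-[(2R,7S,8R,4Z)-7-bromo-8-ethyl-3,6,7,8-tetrahydro-2H-oxocin-2-yl]hex-3-en-5-yn-1-ol
Conditions: K2CO3 (cat.), MeOH, 0 °C → rt
Reagents that add atoms: none
Why: Base-catalysed methanolysis (protodesilylation) of the alkynyl C–Si bond, done before acetylation so that no ester is exposed to methoxide.

Step 18
Reactants: 28 (1R,3E)-1-[(2R,7S,8R,4Z)-7-bromo-8-ethyl-3,6,7,8-tetrahydro-2H-oxocin-2-yl]hex-3-en-5-yn-1-ol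
Product: 29 (1R,3E)-1-[(2R,7S,8R,4Z)-7-bromo-8-ethyl-3,6,7,8-tetrahydro-2H-oxocin-2-yl]hex-3-en-5-yn-1-yl acetate (target)
Conditions: Ac2O, pyridine, DMAP (cat.), CH2Cl2, 0 °C → rt
Reagents that add atoms: acetic anhydride, CC(=O)OC(C)=O
Why: DMAP-catalysed acylation of the C6 alcohol with retention completes the target without touching any stereocentre.

## Compound list

1 | (R)-trityl glycidyl ether | C(OC(c1ccccc1)(c1ccccc1)c1ccccc1)[C@H]1CO1 | starting material
2 | allylmagnesium bromide | C=CC[Mg]Br | starting material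
3 | (2R)-1-(trityloxy)hex-5-en-2-ol | C=CCC[C@@H](O)COC(c1ccccc1)(c1ccccc1)c1ccccc1 | intermediate
4 | (2R)-2-(benzyloxy)-1-(trityloxy)hex-5-ene | C=CCC[C@@H](OCc1ccccc1)COC(c1ccccc1)(c1ccccc1)c1ccccc1 | intermediate
5 | (2R)-2-(benzyloxy)hex-5-en-1-ol | C=CCC[C@@H](OCc1ccccc1)CO | intermediate
6 | (2R)-2-(benzyloxy)hex-5-enal | C=CCC[C@@H](OCc1ccccc1)C=O | intermediate
7 | ethylmagnesium bromide | CC[Mg]Br | starting material
8 | (3R,4R)-4-(benzyloxy)oct-7-en-3-ol | CC[C@@H](O)[C@H](OCc1ccccc1)CCC=C | intermediate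
9 | glycolic acid | OCC(=O)O | starting material
10 | tert-butyldiphenylsilyl 2-(tert-butyldiphenylsilyloxy)acetate (not isolated) | CC(C)(C)[Si](c1ccccc1)(c1ccccc1)OCC(=O)O[Si](c1ccccc1)(c1ccccc1)C(C)(C)C | intermediate
11 | 2-(tert-butyldiphenylsilyloxy)acetic acid | CC(C)(C)[Si](c1ccccc1)(c1ccccc1)OCC(=O)O | intermediate
12 | (3R,4R)-4-(benzyloxy)oct-7-en-3-yl 2-(tert-butyldiphenylsilyloxy)acetate | O=C(CO[Si](c1ccccc1)(c1ccccc1)C(C)(C)C)O[C@H](CC)[C@H](OCc1ccccc1)CCC=C | intermediate
13 | diisobutylaluminium hemiacetal of 12 (not isolated) | CC(C)C[Al](CC(C)C)OC(CO[Si](c1ccccc1)(c1ccccc1)C(C)(C)C)O[C@H](CC)[C@H](OCc1ccccc1)CCC=C | intermediate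
14 | 1-acetoxy-2-(tert-butyldiphenylsilyloxy)ethyl ether of (3R,4R)-4-(benzyloxy)oct-7-en-3-ol, acetal carbon as a mixture | CC(=O)OC(CO[Si](c1ccccc1)(c1ccccc1)C(C)(C)C)O[C@H](CC)[C@H](OCc1ccccc1)CCC=C | intermediate
15 | (E)-oxocarbenium ion at C7, acetoxytetrabromostannate as counter-ion (not isolated) | C=CCC[C@@H](OCc1ccccc1)[C@@H](CC)/[O+]=C/CO[Si](c1ccccc1)(c1ccccc1)C(C)(C)C | intermediate
16 | (2R,3R,8R,5Z)-3-(benzyloxy)-8-[(tert-butyldiphenylsilyloxy)methyl]-2-ethyl-3,4,7,8-tetrahydro-2H-oxocine | CC(C)(C)[Si](c1ccccc1)(c1ccccc1)OC[C@H]1C/C=C\C[C@@H](OCc2ccccc2)[C@@H](CC)O1 | intermediate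
17 | (2R,3R,8R,5Z)-8-[(tert-butyldiphenylsilyloxy)methyl]-2-ethyl-3,4,7,8-tetrahydro-2H-oxocin-3-ol | CC(C)(C)[Si](c1ccccc1)(c1ccccc1)OC[C@H]1C/C=C\C[C@@H](O)[C@@H](CC)O1 | intermediate
18 | C12 alkoxy(trioctyl)phosphonium bromide of 17 (not isolated) | CC(C)(C)[Si](c1ccccc1)(c1ccccc1)OC[C@H]1C/C=C\C[C@@H](O[P+](CCCCCCCC)(CCCCCCCC)CCCCCCCC)[C@@H](CC)O1.[Br-] | intermediate
19 | (2R,3S,8R,5Z)-3-bromo-8-[(tert-butyldiphenylsilyloxy)methyl]-2-ethyl-3,4,7,8-tetrahydro-2H-oxocine | CC(C)(C)[Si](c1ccccc1)(c1ccccc1)OC[C@H]1C/C=C\C[C@H](Br)[C@@H](CC)O1 | intermediate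
20 | [(2R,7S,8R,4Z)-7-bromo-8-ethyl-3,6,7,8-tetrahydro-2H-oxocin-2-yl]methanol | OC[C@H]1C/C=C\C[C@H](Br)[C@@H](CC)O1 | intermediate
21 | (2R,7S,8R,4Z)-7-bromo-8-ethyl-3,6,7,8-tetrahydro-2H-oxocine-2-carbaldehyde | O=C[C@H]1C/C=C\C[C@H](Br)[C@@H](CC)O1 | intermediate
22 | allenyltributylstannane | C=C=C[Sn](CCCC)(CCCC)CCCC | starting material
23 | (1R)-1-[(2R,7S,8R,4Z)-7-bromo-8-ethyl-3,6,7,8-tetrahydro-2H-oxocin-2-yl]but-3-yn-1-ol | C#CC[C@@H](O)[C@H]1C/C=C\C[C@H](Br)[C@@H](CC)O1 | intermediate
24 | (E)-alkenylzirconocene chloride of 23, hydroxyl as zirconocene chloride alkoxide (not isolated) | Cl[Zr](C3C=CC=C3)(C4C=CC=C4)/C=C/C[C@@H](O[Zr](Cl)(C5C=CC=C5)C6C=CC=C6)[C@H]1C/C=C\C[C@H](Br)[C@@H](CC)O1 | intermediate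
25 | (1R,3E)-1-[(2R,7S,8R,4Z)-7-bromo-8-ethyl-3,6,7,8-tetrahydro-2H-oxocin-2-yl]-4-iodobut-3-en-1-ol | I/C=C/C[C@@H](O)[C@H]1C/C=C\C[C@H](Br)[C@@H](CC)O1 | intermediate
26 | trimethylsilylacetylene | C#C[Si](C)(C)C | starting material
27 | (1R,3E)-1-[(2R,7S,8R,4Z)-7-bromo-8-ethyl-3,6,7,8-tetrahydro-2H-oxocin-2-yl]-6-(trimethylsilyl)hex-3-en-5-yn-1-ol | C[Si](C)(C)C#C/C=C/C[C@@H](O)[C@H]1C/C=C\C[C@H](Br)[C@@H](CC)O1 | intermediate
28 | (1R,3E)-1-[(2R,7S,8R,4Z)-7-bromo-8-ethyl-3,6,7,8-tetrahydro-2H-oxocin-2-yl]hex-3-en-5-yn-1-ol | C#C/C=C/C[C@@H](O)[C@H]1C/C=C\C[C@H](Br)[C@@H](CC)O1 | intermediate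
29 | (1R,3E)-1-[(2R,7S,8R,4Z)-7-bromo-8-ethyl-3,6,7,8-tetrahydro-2H-oxocin-2-yl]hex-3-en-5-yn-1-yl acetate | C#C/C=C/C[C@@H](OC(C)=O)[C@H]1C/C=C\C[C@H](Br)[C@@H](CC)O1 | target

## Step count and risks

Total step count: 18. Longest linear sequence: 17 (steps 1–5 and 7–18). Step 6 is the one-step side branch.

**Step 9 (ring closure).**
- What may go wrong: the unactivated monosubstituted alkene may be too slow a nucleophile for an oxocarbenium ion that the neighbouring silyloxy group destabilises. Other processes could then take over: capture of the cation by the C12 benzyloxy oxygen with loss of the benzyl group, proton loss to an enol ether, bromide capture at C9, or acetal exchange between molecules.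
- Fallback: close the ring at C9=C10 by metathesis instead of at C7–C8 by a cation. It sets out from 8 and returns at 16.
- The terminal alkene of 8 is moved one position inward by the palladium hydride formed from catalytic Pd(dba)2, P(t-Bu)3 and isobutyryl chloride (toluene, 80 °C), giving (3R,4R,6E)-4-(benzyloxy)oct-6-en-3-ol F1.
- NaH and bromoacetic acid in THF give 2-{[(3R,4R,6E)-4-(benzyloxy)oct-6-en-3-yl]oxy}acetic acid F2.
- Pivaloyl chloride and Et3N, then the lithium salt of (S)-4-benzyl-2-oxazolidinone, give the N-glycolyl oxazolidinone F3.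
- NaN(SiMe3)2 and allyl iodide (THF, −78 → −45 °C) alkylate the chelated Z-enolate on the face away from the benzyl group. This sets (7R) in the allylated imide F4.
- NaBH4 in THF–water removes the auxiliary and gives (2R)-2-{[(3R,4R,6E)-4-(benzyloxy)oct-6-en-3-yl]oxy}pent-4-en-1-ol F5, and TBDPSCl with imidazole gives the silyl ether diene F6.
- Second-generation Grubbs catalyst in refluxing CH2Cl2 at high dilution closes the oxocene with loss of propene, helped by the gauche preference of the vicinal C12 and C13 oxygens, and delivers 16.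

**Step 14 (propargylation).**
- What may go wrong: the hindered ring oxygen may bind magnesium only weakly, which would bring poor facial selectivity at C6. The allenylstannane may also react sluggishly with so mild a Lewis acid.
- Fallback: invert the carbinol rather than rely on the chelate. It sets out from 21 and returns at 23.
- With the monodentate BF3·OEt2 (CH2Cl2, −78 °C), 22 should add under Felkin–Anh control to give (1S)-1-[(2R,7S,8R,4Z)-7-bromo-8-ethyl-3,6,7,8-tetrahydro-2H-oxocin-2-yl]but-3-yn-1-ol F7. Any (6S) material from step 14 can be pooled with it.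
- A Mitsunobu reaction (4-nitrobenzoic acid, PPh3, DIAD, THF) inverts C6 and gives the (1R)-4-nitrobenzoate F8.
- K2CO3 in MeOH removes the ester and returns 23.

**Step 11 (bromination with inversion).**
- What may go wrong: substitution at the hindered C12 may be overtaken by E2 elimination toward the ring alkene, or by participation of the ring oxygen, which would erode the inversion.
- Fallback: separate activation from displacement. It sets out from 17 and returns at 19.
- ClCH2SO2Cl and 2,6-lutidine (CH2Cl2, 0 °C) give the isolable C12 chloromethanesulfonate F9.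
- Soluble n-Bu4NBr (toluene, 50 °C) then displaces it by SN2 at a lower temperature and a high bromide concentration to give 19.

## Further compounds

F1 | step 9 | (3R,4R,6E)-4-(benzyloxy)oct-6-en-3-ol | CC[C@@H](O)[C@H](OCc1ccccc1)C/C=C/C
F2 | step 9 | 2-{[(3R,4R,6E)-4-(benzyloxy)oct-6-en-3-yl]oxy}acetic acid | OC(=O)CO[C@H](CC)[C@H](OCc1ccccc1)C/C=C/C
F3 | step 9 | (4S)-4-benzyl-3-(2-{[(3R,4R,6E)-4-(benzyloxy)oct-6-en-3-yl]oxy}acetyl)-1,3-oxazolidin-2-one | O=C(CO[C@H](CC)[C@H](OCc1ccccc1)C/C=C/C)N1[C@@H](Cc2ccccc2)COC1=O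
F4 | step 9 | (4S)-4-benzyl-3-[(2R)-2-{[(3R,4R,6E)-4-(benzyloxy)oct-6-en-3-yl]oxy}pent-4-enoyl]-1,3-oxazolidin-2-one | C=CC[C@@H](O[C@H](CC)[C@H](OCc1ccccc1)C/C=C/C)C(=O)N1[C@@H](Cc2ccccc2)COC1=O
F5 | step 9 | (2R)-2-{[(3R,4R,6E)-4-(benzyloxy)oct-6-en-3-yl]oxy}pent-4-en-1-ol | C=CC[C@@H](O[C@H](CC)[C@H](OCc1ccccc1)C/C=C/C)CO
F6 | step 9 | tert-butyldiphenylsilyl ether of F5 | C=CC[C@@H](O[C@H](CC)[C@H](OCc1ccccc1)C/C=C/C)CO[Si](c1ccccc1)(c1ccccc1)C(C)(C)C
F7 | step 14 | (1S)-1-[(2R,7S,8R,4Z)-7-bromo-8-ethyl-3,6,7,8-tetrahydro-2H-oxocin-2-yl]but-3-yn-1-ol | C#CC[C@H](O)[C@H]1C/C=C\C[C@H](Br)[C@@H](CC)O1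
F8 | step 14 | (1R)-1-[(2R,7S,8R,4Z)-7-bromo-8-ethyl-3,6,7,8-tetrahydro-2H-oxocin-2-yl]but-3-yn-1-yl 4-nitrobenzoate | C#CC[C@@H](OC(=O)c2ccc(cc2)[N+](=O)[O-])[C@H]1C/C=C\C[C@H](Br)[C@@H](CC)O1
F9 | step 11 | (2R,3R,8R,5Z)-8-[(tert-butyldiphenylsilyloxy)methyl]-2-ethyl-3,4,7,8-tetrahydro-2H-oxocin-3-yl chloromethanesulfonate | CC(C)(C)[Si](c1ccccc1)(c1ccccc1)OC[C@H]1C/C=C\C[C@@H](OS(=O)(=O)CCl)[C@@H](CC)O1
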